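**Plan**
1. The retrosynthesis first cuts the O6–benzyl bond (protecting group). It then cuts the ether bond between the oxygen on C3 of the 6-hydroxy-7-methoxycoumarin (unprimed) and C7' of the second coumarin (primed), the only bond joining the two halves.
2. Enabling feature: the oxygen on C3 is the acidic, fully enolised OH of an α-keto lactone (C2=O, C3–OH, C3=C4 in the pyranone ring). The unprimed ring can therefore carry the oxygen, and C7' can enter as an arylboron partner under copper(II)/air.
3. The unprimed pyranone ring is cut at O1–C2 and C3–C4 to 5-(benzyloxy)-2-hydroxy-4-methoxybenzaldehyde and N-acetylglycine. The aldehyde comes from O-benzylvanillin by Baeyer–Villiger oxidation and ortho-formylation.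
4. The primed ring system is bought as umbelliferone, and its C7–O bond is exchanged for C7–B through the triflate.
5. Forward order: the benzene ring is substituted, the unprimed pyranone ring is closed, N is exchanged for O at C3, the ether is joined, and the benzyl group is removed.
6. Stereochemistry: the target has none, so the control needed is regiochemical (formylation site) and chemoselective (O- versus C4-arylation).

Key step: step 7

Remark: the target has no stereocentre and no hindered axis (the ether rotates freely), so it is achiral. Its constitution defines it completely and no step has to control configuration.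

**Step 1**
Reactants: 1 4-(benzyloxy)-3-methoxybenzaldehyde (O-benzylvanillin)
Product: 3 4-(benzyloxy)-3-methoxyphenol, via 4-(benzyloxy)-3-methoxyphenyl formate 2 (not isolated)
Conditions: mCPBA, CH2Cl2, 0 °C to rt; wash (aq Na2S2O3, NaHCO3), concentrate; crude 2, K2CO3 (cat.), MeOH, rt
Reagents that add atoms: mCPBA (3-chloroperoxybenzoic acid), OOC(=O)c1cccc(Cl)c1
Why: Baeyer–Villiger (Dakin-type) oxidation, in which the electron-rich aryl group para to the benzyloxy oxygen migrates in the Criegee adduct in preference to hydride, and the aryl formate 2 is then transesterified by methanol without touching the benzyl or methyl ether.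

**Step 2**
Reactants: 3 4-(benzyloxy)-3-methoxyphenol
Product: 4 5-(benzyloxy)-2-hydroxy-4-methoxybenzaldehyde
Conditions: MgCl2 (anhydrous), Et3N, (CH2O)n, MeCN, reflux; 1 M HCl work-up
Reagents that add atoms: formaldehyde (as paraformaldehyde), C=O
Why: Casnati–Skattebøl magnesium-mediated ortho-formylation, in which the magnesium phenoxide delivers formaldehyde only ortho to the OH, the site between OH and OMe is sterically shut so the position para to OMe reacts, and a second formaldehyde oxidises the salicyl alkoxide to the aldehyde by hydride transfer.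

**Step 3**
Reactants: 4 5-(benzyloxy)-2-hydroxy-4-methoxybenzaldehyde; 5 N-acetylglycine
Product: 7 N-[6-(benzyloxy)-7-methoxy-2-oxo-2H-chromen-3-yl]acetamide, via 2-methyl-1,3-oxazol-5(4H)-one 6 (not isolated)
Conditions: NaOAc (anhydrous), Ac2O, 110 °C
Reagents that add atoms: none
Why: Erlenmeyer–Plöchl azlactone condensation, in which acetic anhydride cyclises 5 to oxazolone 6, its C4 enolate adds to the aldehyde (C3–C4), the neighbouring phenol oxygen opens the oxazolone by acyl transfer (O1–C2), and loss of water gives the 3-acetamidocoumarin, the standard outcome for salicylaldehydes.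

**Step 4**
Reactants: 7 N-[6-(benzyloxy)-7-methoxy-2-oxo-2H-chromen-3-yl]acetamide
Product: 9 6-(benzyloxy)-3-hydroxy-7-methoxy-2H-chromen-2-one, via 3-amino-6-(benzyloxy)-7-methoxy-2H-chromen-2-one 8 (not isolated)
Conditions: 3 M aq HCl, 1,4-dioxane, reflux, N2
Reagents that add atoms: water, O
Why: Acid hydrolysis of an enamide, in which the acetamide is cleaved to enamine 8, protonation at C4 gives an iminium ion that water hydrolyses with loss of ammonium, and the α-keto lactone settles as its conjugated enol 9, while aryl benzyl and methyl ethers should tolerate dilute aqueous HCl and the lactone stays closed in acid.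

**Step 5**
Reactants: 10 umbelliferone (7-hydroxy-2H-chromen-2-one)
Product: 11 2-oxo-2H-chromen-7-yl trifluoromethanesulfonate
Conditions: Tf2O, pyridine, CH2Cl2, 0 °C to rt
Reagents that add atoms: trifluoromethanesulfonic anhydride, O=S(=O)(OS(=O)(=O)C(F)(F)F)C(F)(F)F
Why: O-sulfonylation of a phenol, in which the single OH of 10 is triflated under pyridine, a base too weak to open the lactone.

**Step 6**
Reactants: 11 2-oxo-2H-chromen-7-yl trifluoromethanesulfonate; 12 bis(pinacolato)diboron
Product: 13 7-(4,4,5,5-tetramethyl-1,3,2-dioxaborolan-2-yl)-2H-chromen-2-one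
Conditions: Pd(dppf)Cl2 (5 mol %), KOAc, 1,4-dioxane, 90 °C
Reagents that add atoms: none
Why: Miyaura borylation, in which oxidative addition of the electron-poor aryl triflate, acetate-assisted transmetalation from 12 and reductive elimination give the aryl pinacol boronate, and KOAc is too weak a base to trigger Suzuki homocoupling or lactone opening.

**Step 7**
Reactants: 9 6-(benzyloxy)-3-hydroxy-7-methoxy-2H-chromen-2-one; 13 7-(4,4,5,5-tetramethyl-1,3,2-dioxaborolan-2-yl)-2H-chromen-2-one
Product: 14 6-(benzyloxy)-7-methoxy-3-[(2-oxo-2H-chromen-7-yl)oxy]-2H-chromen-2-one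
Conditions: 13 (1.5 equiv), Cu(OAc)2 (1 equiv), pyridine (3 equiv), B(OH)3 (2 equiv), 4 Å MS, MeCN, dry air, 60 °C
Reagents that add atoms: none
Why: Chan–Lam–Evans oxidative O-arylation: pyridine deprotonates the acidic C3 enol of 9 and its oxygen binds copper(II), the C7' aryl group of 13 passes from boron to copper, disproportionation with a second copper(II) gives an aryl–copper(III) enolate, and C–O reductive elimination forms the O–C7' bond while air returns copper(I) to copper(II), so that copper ends as it began. The closest known reaction type is the copper(II) acetate/amine coupling of phenols and hydroxy-heteroarenes with arylboronic acids and their pinacol esters, and 9, a ring-locked and fully enolised α-keto lactone, behaves as such an acidic phenol. No ring closes and no stereocentre forms. The step needs O- over C4-arylation of the ambident enol and no oxidative C4–C4 dimerisation, which the inner-sphere transfer from the copper-bound oxygen, the absence of strong base and the excess of 13 should secure. Boric acid takes up pinacol that would otherwise tie up copper, and the sieves suppress hydroxylation of 13 to a phenol that would compete as a second O-nucleophile. The only other phenol oxygen (O6) is masked as the benzyl ether, and both lactones meet nothing more nucleophilic than pyridine.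

**Step 8**
Reactants: 14 6-(benzyloxy)-7-methoxy-3-[(2-oxo-2H-chromen-7-yl)oxy]-2H-chromen-2-one
Product: 15 6-hydroxy-7-methoxy-3-[(2-oxo-2H-chromen-7-yl)oxy]-2H-chromen-2-one (target)
Conditions: BCl3 (1 M in CH2Cl2, 4 equiv), pentamethylbenzene (5 equiv), CH2Cl2, −78 °C; MeOH quench, aqueous work-up
Reagents that add atoms: none
Why: Lewis-acid debenzylation with a non-basic cation scavenger, in which BCl3 activates the benzyl ether oxygen and the benzyl cation is passed to pentamethylbenzene (Friedel–Crafts alkylation) at −78 °C, where the methyl ether, the C3–O–C7' ether and both lactone C=C bonds should stay intact.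

**Compound list**
1 | 4-(benzyloxy)-3-methoxybenzaldehyde (O-benzylvanillin) | COc1cc(C=O)ccc1OCc1ccccc1 | starting material
2 | 4-(benzyloxy)-3-methoxyphenyl formate | COc1cc(OC=O)ccc1OCc1ccccc1 | intermediate (not isolated)
3 | 4-(benzyloxy)-3-methoxyphenol | COc1cc(O)ccc1OCc1ccccc1 | intermediate
4 | 5-(benzyloxy)-2-hydroxy-4-methoxybenzaldehyde | COc1cc(O)c(C=O)cc1OCc1ccccc1 | intermediate
5 | N-acetylglycine | CC(=O)NCC(=O)O | starting material
6 | 2-methyl-1,3-oxazol-5(4H)-one | CC1=NCC(=O)O1 | intermediate (not isolated)
7 | N-[6-(benzyloxy)-7-methoxy-2-oxo-2H-chromen-3-yl]acetamide | COc1cc2oc(=O)c(NC(C)=O)cc2cc1OCc1ccccc1 | intermediate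
8 | 3-amino-6-(benzyloxy)-7-methoxy-2H-chromen-2-one | COc1cc2oc(=O)c(N)cc2cc1OCc1ccccc1 | intermediate (not isolated)
9 | 6-(benzyloxy)-3-hydroxy-7-methoxy-2H-chromen-2-one | COc1cc2oc(=O)c(O)cc2cc1OCc1ccccc1 | intermediate
10 | umbelliferone (7-hydroxy-2H-chromen-2-one) | Oc1ccc2ccc(=O)oc2c1 | starting material
11 | 2-oxo-2H-chromen-7-yl trifluoromethanesulfonate | O=c1ccc2ccc(OS(=O)(=O)C(F)(F)F)cc2o1 | intermediate
12 | bis(pinacolato)diboron | CC1(C)OB(OC1(C)C)B1OC(C)(C)C(C)(C)O1 | starting material
13 | 7-(4,4,5,5-tetramethyl-1,3,2-dioxaborolan-2-yl)-2H-chromen-2-one | CC1(C)OB(OC1(C)C)c1ccc2ccc(=O)oc2c1 | intermediate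
14 | 6-(benzyloxy)-7-methoxy-3-[(2-oxo-2H-chromen-7-yl)oxy]-2H-chromen-2-one | COc1cc2oc(=O)c(Oc3ccc4ccc(=O)oc4c3)cc2cc1OCc1ccccc1 | intermediate
15 | 6-hydroxy-7-methoxy-3-[(2-oxo-2H-chromen-7-yl)oxy]-2H-chromen-2-one | COc1cc2oc(=O)c(Oc3ccc4ccc(=O)oc4c3)cc2cc1O | target

Total step count: 8. Longest linear sequence: 6 (steps 1, 2, 3, 4, 7, 8). Steps 5 and 6 form the convergent branch.

**Steps most likely to fail**

Step 7. Transmetalation of the pinacol boronate may be slow. Copper may also be held back by chelation between the C3 oxygen and the C2 carbonyl, so that protodeboronation or hydroxylation of the boron partner and oxidative coupling of the enol at C4 overtake ether formation. The fallback sets out from 10 and 4, comes back at 14, and builds the unprimed pyranone ring around an ether oxygen that is already in place. Umbelliferone 10 is alkylated with tert-butyl bromoacetate (K2CO3, acetone, reflux) to tert-butyl 2-[(2-oxo-2H-chromen-7-yl)oxy]acetate F1. TFA in CH2Cl2 then frees 2-[(2-oxo-2H-chromen-7-yl)oxy]acetic acid F2. A Perkin–Oglialoro condensation of F2 with salicylaldehyde 4 (Ac2O, Et3N, 110 °C) forms C3–C4 and O1–C2 and gives 14.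

Step 4. The long acidic reflux may erode the benzyl ether, or the hydrolysis may stall at the amine stage. The fallback sets out from 4, comes back at 9, and brings the C3 oxygen in with the two-carbon unit, so that no nitrogen has to be hydrolysed. Compound 4 is O-acylated with acetoxyacetyl chloride (Et3N, CH2Cl2, 0 °C) to 4-(benzyloxy)-2-formyl-5-methoxyphenyl 2-(acetyloxy)acetate F3. On warming with more Et3N, F3 closes by intramolecular Knoevenagel-type aldol condensation to 6-(benzyloxy)-7-methoxy-2-oxo-2H-chromen-3-yl acetate F4. Catalytic K2CO3 in MeOH at 0 °C removes the activated enol acetate and gives 9.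

Step 3. O-Acetylation of the phenol may outrun condensation at an aldehyde that is deactivated by its para methoxy group. The condensation may also stall at an arylidene stage whose geometry keeps the phenol oxygen away from the oxazolone carbonyl. The fallback sets out from 4 and comes back at 8. Knoevenagel condensation and lactonisation of 4 with ethyl nitroacetate (piperidine and AcOH, both catalytic, toluene, reflux with water removal) gives 6-(benzyloxy)-7-methoxy-3-nitro-2H-chromen-2-one F5. Iron powder with NH4Cl in aqueous EtOH reduces the nitro group without touching the benzyl ether and gives 8. Compound 8 is then isolated and hydrolysed under the conditions of step 4.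

**Further compounds**
F1 | step 7 | tert-butyl 2-[(2-oxo-2H-chromen-7-yl)oxy]acetate | CC(C)(C)OC(=O)COc1ccc2ccc(=O)oc2c1
F2 | step 7 | 2-[(2-oxo-2H-chromen-7-yl)oxy]acetic acid | OC(=O)COc1ccc2ccc(=O)oc2c1
F3 | step 4 | 4-(benzyloxy)-2-formyl-5-methoxyphenyl 2-(acetyloxy)acetate | COc1cc(OC(=O)COC(C)=O)c(C=O)cc1OCc1ccccc1
F4 | step 4 | 6-(benzyloxy)-7-methoxy-2-oxo-2H-chromen-3-yl acetate | COc1cc2oc(=O)c(OC(C)=O)cc2cc1OCc1ccccc1
F5 | step 3 | 6-(benzyloxy)-7-methoxy-3-nitro-2H-chromen-2-one | COc1cc2oc(=O)c([N+](=O)[O-])cc2cc1OCc1ccccc1
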